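## The problem

Selaginellin A is built on one benzene ring (ring A) that carries four different carbon substituents side by side: a methyl group on C1, a (4-hydroxyphenyl)ethynyl group on C2, a diarylmethylidene carbon on C3 that belongs to a p-quinone methide (phenyl on one side, cyclohexadienone on the other) and a 4-hydroxyphenyl ring (ring B) on C4. The task is therefore one of regiochemistry on a crowded 1,2,3,4-tetrasubstituted arene, and of forming a fully arylated carbon at C3 between two ortho neighbours. There is no stereocentre in the target; the tertiary carbinol that precedes the quinone methide is chiral, but it is made as the racemate and its configuration vanishes on dehydration, so nothing has to be controlled or relayed. The groups that will not stand rough treatment are the quinone methide (an electrophile toward water, alcohols and amines), the free phenols, and the diarylalkyne, which sits ortho to a carbon that is in turn a ketone, an alkoxide and a cation and can be attacked by each of them. This argues for methyl ethers throughout, for the quinone methide as the last event, and for keeping ketone and alkyne apart as long as possible. The feature that allows a short route is that the substituents on C1, C2 and C3 are, at a lower oxidation level, the two methyl groups and the carboxyl group of 2,3-dimethylbenzoic acid. The carboxyl group has a single free ortho C–H, which is C4, and it acidifies only the methyl group next to it, the future inner alkyne carbon; a lactone bridge from the carboxyl oxygen to the acylated methyl group then holds the carbinol carbon and both alkyne carbons in one six-membered ring.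

## Retrosynthesis

**15 from 14.** No skeletal bond is cut. The exocyclic double bond of the quinone methide is read as a dehydrated 4-hydroxyphenyl carbinol and the three phenols as methyl ethers. Making this the last operation, in preference to cutting an aryl group from the quinone methide itself, keeps the one electrophilic, chromatography-sensitive function out of every earlier intermediate. Carbinol 14 is a neutral, storable tertiary alcohol. The forward reaction has to cleave three aryl methyl ethers and ionise the carbinol without touching the neighbouring alkyne.

**14 from 11 and 13 (made from 12).** The bond between the carbinol carbon and the 4-methoxyphenyl ring is cut. Of the two aryl groups that could be added last, the anisyl group is chosen, because phenyl ketone 11 is the more electrophilic of the two possible benzophenones and aryllithium 13 is the more nucleophilic partner. The cut removes one ring and the only stereocentre of the route. The forward reaction is an addition to a di-ortho-substituted diaryl ketone, made feasible by the slim alkyne on one flank.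

**11 from 7 and 8.** The carbonyl–phenyl bond is cut, and the triple bond is read as an enol derivative that has lost the elements of a sulfonic acid. The enol oxygen and the carbonyl carbon are then joined as a six-membered enol lactone, isocoumarin 7. Two neighbouring cuts were weighed. A Sonogashira cut at C2 would need a 2-halobenzophenone with substituents on both sides, and nothing in such a ring would anchor the regiochemistry of its preparation. Adding both aryllithiums to the lactone before releasing the alkyne was put aside, because after the first addition the ketone is part of an anionic, cross-conjugated keto-enolate that should resist the second; releasing the alkyne first returns a neutral ketone. Lactone 7 is simpler by one aryl ring and hides the mutually reactive ketone–alkyne pair. The forward reaction asks for mono-addition of 8, trapping of the enolate oxygen that is set free, and anti elimination.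

**7 from 3 and 4 (key disconnection).** The lactone C–O bond and the bond between the benzylic carbon and the acyl carbon are cut; the latter is the bond between the two future alkyne carbons. This leaves benzoic acid 3, whose C2 methyl group is the nucleophile, and the commercial ester 4. Against an isocoumarin synthesis from a 2-halobenzoate and an arylacetylene, this cut uses C–H acidity in place of a halide that would be hard to place between two substituents. The forward reaction must deprotonate only the methyl group next to the carboxylate and must stop after one acylation.

**3 from 1 and 2.** The biaryl bond between C4 and ring B is cut. The carboxyl group that will become the carbinol carbon directs palladium to its only free ortho C–H, so no halogenated dimethylbenzoate has to be prepared. Both 1 and 2 are commercial. The forward reaction must arylate once and must not decarboxylate the product.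

## Roads not taken

**Alternative 1:** The cut is at the C3–carbonyl bond and the C2–alkyne bond together. Three components, 4-chloro-2-iodotoluene A1, benzoic anhydride A2 and 4-ethynylanisole A3, would be joined in a Catellani reaction under Pd(OAc)2 catalysis. In it A2 acylates the C–H ortho to iodine and A3 terminates the sequence at the ipso carbon, giving [6-chloro-2-[(4-methoxyphenyl)ethynyl]-3-methylphenyl](phenyl)methanone A4. A Suzuki–Miyaura coupling at the chloride of A4 would then install ring B and arrive at ketone 11.
- Merits: three simple components, high convergence, and the ortho methyl group of A1 guarantees mono-functionalisation.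
- Weak points: the C–H to be acylated lies between the iodine-bearing and the chlorine-bearing carbons of A1, a hindered site for palladacycle formation. The terminal alkyne A3 can couple directly at the iodide before the acylation by A2 has taken place. The later coupling has to take place at the chloride of A4, which is flanked by a benzoyl group.
- Comparison: in step count this road is better, two steps to 11 against three and four steps in all against five. The chosen plan sets against this that each of its bonds is made in a two-component reaction whose site is fixed by the substrate (one ortho C–H, one acidic methyl group), with no three-component chemoselectivity to tune.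

**Alternative 2:** Ring A itself is cut, at C1–C6, C4–C5 and C2–C3. The ester-tethered diyne 1,3-bis(4-methoxyphenyl)-1-phenylprop-2-yn-1-yl but-2-ynoate A5 and acetylene A6 would be cyclotrimerised with RhCl(PPh3)3 (monovalent rhodium) to the racemic phthalide 3,4-bis(4-methoxyphenyl)-7-methyl-3-phenylisobenzofuran-1(3H)-one A7.
- Merits: the substitution pattern of ring A is unambiguous, and both aryl groups are on the carbinol carbon before ring A exists. In this respect it is better than the chosen plan, which must bring a nucleophile to a di-ortho-substituted ketone.
- Weak points: A5 is the ester of a tertiary, doubly benzylic propargylic alcohol, which is hard to acylate and prone to ionise. An ester tether disfavours the conformation needed for cyclisation, one alkyne terminus is aryl-capped, and A6 would have to be supplied in excess to suppress self-condensation of A5. The lactone carbonyl of A7 is only the first alkyne carbon, so reduction to the lactol, one-carbon homologation to the terminal alkyne and Sonogashira coupling with 2 are still required before 14 is reached.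
- Comparison: roughly eight steps against five. The chosen plan sets its own lactone, in which both alkyne carbons are already present at the right oxidation level, against the hindered addition that this road avoids.

**Alternative 3:** Ring A is cut at C3–C4 and C1–C2. The diynone 5-(4-methoxyphenyl)-1-phenylpenta-2,4-diyn-1-one A8 would add through its carbonyl-conjugated triple bond to (1E,3E)-1-(4-methoxyphenyl)penta-1,3-diene A9 in a Diels–Alder reaction, and a quinone oxidant would aromatise the cyclohexadiene in the same flask. The product, [6-(4-methoxyphenyl)-2-[(4-methoxyphenyl)ethynyl]-3-methylphenyl](phenyl)methanone A10, is the same compound as ketone 11.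
- Merits: the most convergent construction, free of transition metals, with all four substituents placed in one step.
- Weak points: regiochemistry rests on the aryl terminus of A9 outweighing the methyl terminus in directing the addition to an ynone whose β-carbon is itself alkynylated, and a regioisomer of A10 would be hard to remove. A 1,4-disubstituted aryl diene is a sluggish diene. A8 and geometrically pure A9 each need their own two or three steps.
- Comparison: on convergence and on avoiding metals this road is better. The chosen plan sets against it a shorter overall count and a regiochemistry that is read off a preformed arene and not decided in a cycloaddition.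

Key step: step 2

Remark: LiN(i-Pr)2 and phenyllithium are taken as commercial solutions, and carbinol 14 is carried as the racemate because its only stereocentre disappears in the last step.

## Route

Step 1
Reactants: 1 2,3-dimethylbenzoic acid; 2 4-iodoanisole
Product: 3 6-(4-methoxyphenyl)-2,3-dimethylbenzoic acid
Conditions: Pd(OAc)2 (5 mol %), AgOAc (1.3 equiv), AcOH, 120 °C
Reagents that add atoms: none
Why: Carboxylate-directed ortho C–H arylation of a benzoic acid with an aryl iodide: the bound carboxylate delivers divalent palladium to the only free ortho C–H (C6), oxidative addition of 2 and reductive elimination form the biaryl bond, and AgOAc takes up iodide. The other ortho position carries a methyl group, so a second arylation is impossible.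

Step 2
Reactants: 3 6-(4-methoxyphenyl)-2,3-dimethylbenzoic acid; 4 methyl 4-methoxybenzoate
Product: 7 3,8-bis(4-methoxyphenyl)-5-methyl-1H-isochromen-1-one, via benzylic dilithio dianion 5 (not isolated), via keto acid 6 (not isolated)
Conditions: LiN(i-Pr)2 (3.2 equiv), THF, −78 → 0 °C; 4 (1.1 equiv), −78 °C → rt; aq. HCl; crude 6, TsOH·H2O (10 mol %), PhMe, reflux (Dean–Stark)
Reagents that add atoms: none
Why: LiN(i-Pr)2 forms the lithium carboxylate and then removes a proton from the C2 methyl group, the only benzylic position whose anion is held by the carboxylate lithium and delocalised into the carboxyl group; the C3 methyl group has neither benefit and the ring B C–H bonds are far less acidic. The benzylic carbon of dianion 5 attacks ester 4 in a Claisen-type acylation, and the third equivalent of base converts the new ketone at once into its enolate, so that neither a second addition nor quenching of unreacted 5 by the product should occur. Acidification releases keto acid 6; under TsOH the carboxyl oxygen adds to the protonated ketone in a 6-exo-trig closure and the hemiketal loses water to give the conjugated enol lactone 7. The closest known reaction type is the acylation of laterally lithiated o-toluic acid dianions with aromatic esters followed by acid cyclisation to 3-arylisocoumarins. No stereocentre is formed; the ring holds the new C=C bond so that its hydrogen is anti to the ring oxygen, the geometry needed in step 3. The selectivity required is the site of deprotonation, which the carboxylate secures, and ring B next to the carboxyl group additionally shields the carboxyl carbon from attack by base or by 5.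

Step 3
Reactants: 7 3,8-bis(4-methoxyphenyl)-5-methyl-1H-isochromen-1-one; 8 phenyllithium
Product: 11 [6-(4-methoxyphenyl)-2-[(4-methoxyphenyl)ethynyl]-3-methylphenyl](phenyl)methanone, via lithium Z-enolate 9 (not isolated), via Z-enol triflate 10 (not isolated)
Conditions: 8 (1.05 equiv), THF, −78 °C; PhNTf2 (1.2 equiv), −78 → 0 °C; t-BuOK (2.5 equiv), 0 °C → rt; H2O
Reagents that add atoms: none
Why: Addition of an aryllithium to the lactone carbonyl of an isocoumarin with ring opening (the reaction used to reach 1-aryl-2-benzopyrylium salts) should give keto-enolate 9 with the Z geometry of the ring, and its negative charge protects the new ketone from a second addition. O-Triflation of the lithium enolate with PhNTf2 and anti E2 elimination of the vinyl triflate (H and OTf trans) by t-BuOK then give the diarylalkyne. Triflate 10 is not isolated because an anisyl-substituted vinyl triflate next to a ketone oxygen could ionise to a benzopyrylium salt on standing.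

Step 4
Reactants: 11 [6-(4-methoxyphenyl)-2-[(4-methoxyphenyl)ethynyl]-3-methylphenyl](phenyl)methanone; 12 4-bromoanisole
Product: 14 (4-methoxyphenyl)[6-(4-methoxyphenyl)-2-[(4-methoxyphenyl)ethynyl]-3-methylphenyl](phenyl)methanol (racemic), via 4-methoxyphenyllithium 13 (not isolated)
Conditions: 12 (1.6 equiv), n-BuLi (1.5 equiv), THF, −78 °C; then 11, −78 → 0 °C; H2O
Reagents that add atoms: none
Why: Bromine–lithium exchange followed by 1,2-addition of an aryllithium to a non-enolisable diaryl ketone; the phenyl ketone is the more electrophilic of the two possible benzophenones and the linear alkyne leaves one flank of the carbonyl open. The new stereocentre is formed without control as the racemate and is removed in step 5; a cold quench keeps the lithium alkoxide from adding to the alkyne.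

Step 5
Reactants: 14 (4-methoxyphenyl)[6-(4-methoxyphenyl)-2-[(4-methoxyphenyl)ethynyl]-3-methylphenyl](phenyl)methanol (racemic)
Product: 15 selaginellin A, 4-[{6-(4-hydroxyphenyl)-2-[(4-hydroxyphenyl)ethynyl]-3-methylphenyl}(phenyl)methylidene]cyclohexa-2,5-dien-1-one
Conditions: BBr3 (6 equiv), CH2Cl2, −78 °C → rt; H2O
Reagents that add atoms: none
Why: Lewis-acid cleavage of the three aryl methyl ethers (bromide attacks the methyl group of the boron-bound ether) with ionisation of the tertiary carbinol; on aqueous work-up the 4-oxygenated trityl cation loses the phenolic proton and gives the p-quinone methide, the dehydrated form that such crowded 4-hydroxyphenyl carbinols adopt. The ring B carbons within reach of the cation are meta to the ring B oxygen, so Friedel–Crafts closure to a fluorene is not activated, and low temperature should spare the diarylalkyne from bromoboration.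

## Compound list

1 | 2,3-dimethylbenzoic acid | Cc1cccc(C(=O)O)c1C | starting material
2 | 4-iodoanisole | COc1ccc(I)cc1 | starting material
3 | 6-(4-methoxyphenyl)-2,3-dimethylbenzoic acid | Cc1ccc(-c2ccc(OC)cc2)c(C(=O)O)c1C | intermediate
4 | methyl 4-methoxybenzoate | COC(=O)c1ccc(OC)cc1 | starting material
5 | lithium 2-(lithiomethyl)-6-(4-methoxyphenyl)-3-methylbenzoate (benzylic dilithio dianion of 3) | [Li]Cc1c(C)ccc(-c2ccc(OC)cc2)c1C(=O)O[Li] | intermediate
6 | 6-(4-methoxyphenyl)-2-[2-(4-methoxyphenyl)-2-oxoethyl]-3-methylbenzoic acid | Cc1ccc(-c2ccc(OC)cc2)c(C(=O)O)c1CC(=O)c1ccc(OC)cc1 | intermediate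
7 | 3,8-bis(4-methoxyphenyl)-5-methyl-1H-isochromen-1-one | Cc1ccc(-c2ccc(OC)cc2)c2c1C=C(c1ccc(OC)cc1)OC2=O | intermediate
8 | phenyllithium | [Li]c1ccccc1 | starting material
9 | lithium (Z)-2-[2-benzoyl-3-(4-methoxyphenyl)-6-methylphenyl]-1-(4-methoxyphenyl)ethen-1-olate | Cc1ccc(-c2ccc(OC)cc2)c(C(=O)c2ccccc2)c1/C=C(\O[Li])c1ccc(OC)cc1 | intermediate
10 | (Z)-2-[2-benzoyl-3-(4-methoxyphenyl)-6-methylphenyl]-1-(4-methoxyphenyl)ethenyl trifluoromethanesulfonate | Cc1ccc(-c2ccc(OC)cc2)c(C(=O)c2ccccc2)c1/C=C(\OS(=O)(=O)C(F)(F)F)c1ccc(OC)cc1 | intermediate
11 | [6-(4-methoxyphenyl)-2-[(4-methoxyphenyl)ethynyl]-3-methylphenyl](phenyl)methanone | Cc1ccc(-c2ccc(OC)cc2)c(C(=O)c2ccccc2)c1C#Cc1ccc(OC)cc1 | intermediate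
12 | 4-bromoanisole | COc1ccc(Br)cc1 | starting material
13 | 4-methoxyphenyllithium | [Li]c1ccc(OC)cc1 | intermediate
14 | (4-methoxyphenyl)[6-(4-methoxyphenyl)-2-[(4-methoxyphenyl)ethynyl]-3-methylphenyl](phenyl)methanol (racemic) | Cc1ccc(-c2ccc(OC)cc2)c(C(O)(c2ccccc2)c2ccc(OC)cc2)c1C#Cc1ccc(OC)cc1 | intermediate
15 | selaginellin A | Cc1ccc(-c2ccc(O)cc2)c(C(=C2C=CC(=O)C=C2)c2ccccc2)c1C#Cc1ccc(O)cc1 | target

## Step count and least certain steps

Total step count: 5. Longest linear sequence: 5 steps (1 → 3 → 7 → 11 → 14 → 15); 2, 4, 8 and 12 enter as purchased building blocks.

**Step 2 (key step).** The most likely failure is deprotonation that is incomplete or goes to the wrong site. The carboxylate of a 2,6-disubstituted acid is twisted out of the ring plane, which weakens both its directing effect and the stabilisation of the benzylic anion. A slow lateral metalation would then compete with metalation of ring B next to the biaryl bond, which closes onto the carboxylate to give a fluorenone, and with attack of the amide base on ester 4. The fallback sets out from 3 and returns at 7. Acid 3 is converted with SOCl2 into 6-(4-methoxyphenyl)-2,3-dimethylbenzoyl chloride F1, and this with Et2NH into N,N-diethyl-6-(4-methoxyphenyl)-2,3-dimethylbenzamide F2, whose neutral tertiary amide is a stronger director than a twisted carboxylate and needs no dianion. s-BuLi/TMEDA (THF, −78 °C) gives N,N-diethyl-2-(lithiomethyl)-6-(4-methoxyphenyl)-3-methylbenzamide F3. Acylation with 4, with a second equivalent of LiN(i-Pr)2 present to take up the product as its enolate, gives N,N-diethyl-6-(4-methoxyphenyl)-2-[2-(4-methoxyphenyl)-2-oxoethyl]-3-methylbenzamide F4. Hot AcOH/aq. HCl closes the lactone with loss of diethylamine and gives 7.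

**Step 3.** Three processes could spoil the telescoped sequence. O-sulfonylation of the delocalised lithium enolate may be slow, so that protonation on work-up is followed by closure of the diketone to a benzopyrylium or lactol species. The anisyl-substituted vinyl triflate may ionise with capture by the ketone oxygen before elimination. tert-Butoxide may attack sulfur and return the enolate. The fallback sets out from 7 and returns at 11, and replaces the inherited enolate and the ionisable triflate by a stepwise, deprotonation-based ketone-to-alkyne conversion. Addition of 8 at −78 °C and a buffered quench give the neutral diketone 2-[2-benzoyl-3-(4-methoxyphenyl)-6-methylphenyl]-1-(4-methoxyphenyl)ethan-1-one F5. KN(SiMe3)2 regenerates the enolate as potassium (Z)-2-[2-benzoyl-3-(4-methoxyphenyl)-6-methylphenyl]-1-(4-methoxyphenyl)ethen-1-olate F6. ClP(O)(OEt)2 converts it into (Z)-2-[2-benzoyl-3-(4-methoxyphenyl)-6-methylphenyl]-1-(4-methoxyphenyl)ethenyl diethyl phosphate F7, which cannot ionise. Lithium 2,2,6,6-tetramethylpiperidide, a base without a transferable hydride, then eliminates diethyl phosphate to give 11.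

**Step 4.** The addition may fail through steric shielding of the di-ortho-substituted carbonyl, or be diverted by electron transfer from the electron-rich aryllithium to the ketone (ketyl formation and reduction), or the lithium alkoxide may add to the neighbouring alkyne on warming. The fallback sets out from 7, returns at 14, and reverses the order in which the two aryl groups are introduced. Step 3 is run with 13 in place of 8, passing through lithium (Z)-2-[2-(4-methoxybenzoyl)-3-(4-methoxyphenyl)-6-methylphenyl]-1-(4-methoxyphenyl)ethen-1-olate F8 and (Z)-2-[2-(4-methoxybenzoyl)-3-(4-methoxyphenyl)-6-methylphenyl]-1-(4-methoxyphenyl)ethenyl trifluoromethanesulfonate F9 to (4-methoxyphenyl)[6-(4-methoxyphenyl)-2-[(4-methoxyphenyl)ethynyl]-3-methylphenyl]methanone F10. Phenyllithium 8 is a poorer electron donor, faces a poorer acceptor in F10, and is available as a concentrated halide-free solution; it is then added in excess to F10 to give 14.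

**Step 1.** The product is a 2,6-disubstituted benzoic acid, and such acids can lose carbon dioxide in the presence of AgOAc and Pd(OAc)2 at 120 °C; the crowded palladacycle may also turn over slowly as iodide accumulates. The fallback sets out from 1 and returns at 3, separating C–H functionalisation from biaryl formation. Pd(OAc)2-catalysed carboxylate-directed ortho iodination (PhI(OAc)2, I2, DMF) gives 6-iodo-2,3-dimethylbenzoic acid F11. Suzuki–Miyaura coupling with 4-methoxyphenylboronic acid (Pd(PPh3)4, K2CO3, dioxane–water, below 100 °C, no silver) gives 3.

## Further compounds

F1 | step 2 | 6-(4-methoxyphenyl)-2,3-dimethylbenzoyl chloride | O=C(Cl)c1c(C)c(C)ccc1-c1ccc(OC)cc1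
F2 | step 2 | N,N-diethyl-6-(4-methoxyphenyl)-2,3-dimethylbenzamide | CCN(CC)C(=O)c1c(C)c(C)ccc1-c1ccc(OC)cc1
F3 | step 2 | N,N-diethyl-2-(lithiomethyl)-6-(4-methoxyphenyl)-3-methylbenzamide | CCN(CC)C(=O)c1c(C[Li])c(C)ccc1-c1ccc(OC)cc1
F4 | step 2 | N,N-diethyl-6-(4-methoxyphenyl)-2-[2-(4-methoxyphenyl)-2-oxoethyl]-3-methylbenzamide | CCN(CC)C(=O)c1c(CC(=O)c2ccc(OC)cc2)c(C)ccc1-c1ccc(OC)cc1
F5 | step 3 | 2-[2-benzoyl-3-(4-methoxyphenyl)-6-methylphenyl]-1-(4-methoxyphenyl)ethan-1-one | Cc1ccc(-c2ccc(OC)cc2)c(C(=O)c2ccccc2)c1CC(=O)c1ccc(OC)cc1
F6 | step 3 | potassium (Z)-2-[2-benzoyl-3-(4-methoxyphenyl)-6-methylphenyl]-1-(4-methoxyphenyl)ethen-1-olate | Cc1ccc(-c2ccc(OC)cc2)c(C(=O)c2ccccc2)c1/C=C(\O[K])c1ccc(OC)cc1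
F7 | step 3 | (Z)-2-[2-benzoyl-3-(4-methoxyphenyl)-6-methylphenyl]-1-(4-methoxyphenyl)ethenyl diethyl phosphate | Cc1ccc(-c2ccc(OC)cc2)c(C(=O)c2ccccc2)c1/C=C(\OP(=O)(OCC)OCC)c1ccc(OC)cc1
F8 | step 4 | lithium (Z)-2-[2-(4-methoxybenzoyl)-3-(4-methoxyphenyl)-6-methylphenyl]-1-(4-methoxyphenyl)ethen-1-olate | Cc1ccc(-c2ccc(OC)cc2)c(C(=O)c2ccc(OC)cc2)c1/C=C(\O[Li])c1ccc(OC)cc1
F9 | step 4 | (Z)-2-[2-(4-methoxybenzoyl)-3-(4-methoxyphenyl)-6-methylphenyl]-1-(4-methoxyphenyl)ethenyl trifluoromethanesulfonate | Cc1ccc(-c2ccc(OC)cc2)c(C(=O)c2ccc(OC)cc2)c1/C=C(\OS(=O)(=O)C(F)(F)F)c1ccc(OC)cc1
F10 | step 4 | (4-methoxyphenyl)[6-(4-methoxyphenyl)-2-[(4-methoxyphenyl)ethynyl]-3-methylphenyl]methanone | Cc1ccc(-c2ccc(OC)cc2)c(C(=O)c2ccc(OC)cc2)c1C#Cc1ccc(OC)cc1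
F11 | step 1 | 6-iodo-2,3-dimethylbenzoic acid | Cc1ccc(I)c(C(=O)O)c1C
A1 | alternative 1 | 4-chloro-2-iodotoluene | Cc1ccc(Cl)cc1I
A2 | alternative 1 | benzoic anhydride | O=C(OC(=O)c1ccccc1)c1ccccc1
A3 | alternative 1 | 4-ethynylanisole | C#Cc1ccc(OC)cc1
A4 | alternative 1 | [6-chloro-2-[(4-methoxyphenyl)ethynyl]-3-methylphenyl](phenyl)methanone | Cc1ccc(Cl)c(C(=O)c2ccccc2)c1C#Cc1ccc(OC)cc1
A5 | alternative 2 | 1,3-bis(4-methoxyphenyl)-1-phenylprop-2-yn-1-yl but-2-ynoate (racemic) | CC#CC(=O)OC(c1ccccc1)(c1ccc(OC)cc1)C#Cc1ccc(OC)cc1
A6 | alternative 2 | acetylene | C#C
A7 | alternative 2 | 3,4-bis(4-methoxyphenyl)-7-methyl-3-phenylisobenzofuran-1(3H)-one (racemic) | Cc1ccc(-c2ccc(OC)cc2)c2c1C(=O)OC2(c1ccccc1)c1ccc(OC)cc1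
A8 | alternative 3 | 5-(4-methoxyphenyl)-1-phenylpenta-2,4-diyn-1-one | O=C(C#CC#Cc1ccc(OC)cc1)c1ccccc1
A9 | alternative 3 | (1E,3E)-1-(4-methoxyphenyl)penta-1,3-diene | C/C=C/C=C/c1ccc(OC)cc1
A10 | alternative 3 | [6-(4-methoxyphenyl)-2-[(4-methoxyphenyl)ethynyl]-3-methylphenyl](phenyl)methanone | Cc1ccc(-c2ccc(OC)cc2)c(C(=O)c2ccccc2)c1C#Cc1ccc(OC)cc1
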